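The product of this flask ends up in three places, dissolved links, crystals and isomer of the product, and what matters is how the charge shares out among them.

    first end groups + second end groups → links + released group (k1 = 0.0551 M⁻¹ s⁻¹)
    links ⇌ isomer of the product (K2 = 2.7, k2 = 0.0284 s⁻¹)
    crystals ⇌ links, rate k3*(cs3 - [links]) while solid is left; crystals form when [links] > cs3 (cs3 = 15 mM, k3 = 0.134 s⁻¹)

first end groups 0.50 M; second end groups 0.980 equiv; time 2.5 h

1. which holds at 2.5 h: what has brought the reaction to rest, or that it has not come to rest (all of the first end groups has reacted / the second end groups has run out first / forward and back rates have come level / it is still moving)
2. how much of the first end groups has reacted by 2.5 h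
3. how much links there is at 2.5 h, in percent of the first end groups charged
4. how much isomer of the product there is at 2.5 h, in percent of the first end groups charged

- amounts and yields of links count crystals too
- given per volume of solution although it is solid: crystals
- the reaction counts as stopped when no species that holds the first end groups changes by six tenths of a point or more over the second half of the time
- run time (flask): 2.5 h

I follow one molecule of links as it forms: at the fork it goes on to the isomer or into the crystals. The isomer step relaxes with a half-life of 0.297 min, short against the 2.5 h, so I take it as level at the end. While crystals stand, I take dissolved links at the solubility s. With K the equilibrium constant of the isomer step and c the charge of first end groups, I fold this into one number: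

φ = K·s/c = 2.7 × 15 mM / 0.50 M = 8.10%

So φ is the share of the charge that stands as isomer beside a saturated solution, and what is made beyond that, less the dissolved links, I expect as crystals. I expect crystals, since solution and isomer together take φ(1 + 1/K) = 11.1% of the charge, less than the 0.980 equiv of second end groups, the limiting reagent. That gives me conversion 98.0%, isomer 8.10% and links 89.9%, crystals counted.

But φ does not say whether that ceiling is reached, so I need a second number. Late on, I reckon the second end groups to decay against the small excess of first end groups with a half-life of

0.349 h

and the run lasts 7.16 of these.

The forecast gives the second end groups has run out first, with conversion 97.99%, links 89.9% and isomer 8.1%, on the ground that “crystallisation pins dissolved links near 15 mM”.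

The simulation of this flask gives the second end groups has run out first at 2.5 h, with 0.014% of the second end groups left, conversion 98.0%, links 89.9% and isomer 8.10%, and crystals at 86.9% within those links. In the neighbouring flask, charged with 0.20 M of first end groups at the same equivalents, the same division gives φ = 20.2%, and so links at 77.8%. That flask gives conversion 97.7%, isomer 20.3% and links 77.4%.

The constants used here are made up; the rest is arithmetic.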